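Both heterocycles are opened at their aryl ketone bonds, C4–C4a and C4''–C4a''. The cut exploits the phloroglucinol pattern of rings A and A''. C4a and C4a'' lie ortho to O1 and O1'', each is pushed by three ring oxygens, and no other carbon is within reach of the C2–C3–C4 tethers (unit 1 offers two symmetry-equivalent sites; in unit 2 C8'' already carries ring B). One twofold intramolecular Friedel–Crafts acylation thus closes both rings C and leaves C2 and C2'' untouched. Its precursor is the open (S,S)-bis(3-aryloxy-3-arylpropanoic acid) on the finished C3'–C8'' biaryl, with benzyl ethers on the ring-A oxygens and electron-poor benzyl carbonates on O4' and O4'''.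

Key step: step 16

Locants: plain numbers and ring B (primed) belong to the naringenin-type unit 1. Double primes belong to the 7-O-methyl unit 2 (benzo ring A''), whose 4-hydroxyphenyl ring B''' takes triple primes.

Remark on the chemistry: the C3'–C8'' axis has three oxygen ortho substituents and is taken to rotate at room temperature, in line with the target SMILES, which holds no axial descriptor. Biaryl intermediates may show rotamer signals.

**Carbinol for unit 2**

Step 1
Reactants: 1 4-hydroxybenzaldehyde
Product: 2 benzyl 4-formylphenyl carbonate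
Conditions: CbzCl (1.1 equiv), Et3N (1.2 equiv), CH2Cl2, 0 °C
Reagents that add atoms: benzyl chloroformate, O=C(Cl)OCc1ccccc1
Why: Carbonate formation by O-acylation of the phenol with a chloroformate is fast at 0 °C, and it is done first so that O4''' is already a poor donor in every later step at the benzylic carbon.

Step 2
Reactants: 2 benzyl 4-formylphenyl carbonate
Product: 3 tert-butyl 3-{4-[(benzyloxycarbonyl)oxy]phenyl}-3-oxopropanoate
Conditions: tert-butyl diazoacetate (1.3 equiv, slow addition), SnCl2 (20 mol%), CH2Cl2, rt
Reagents that add atoms: tert-butyl diazoacetate, CC(C)(C)OC(=O)C=[N+]=[N-]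
Why: Roskamp homologation, in which the diazo carbon adds to the SnCl2-activated aldehyde and loss of N2 with a 1,2-hydride shift gives the β-keto ester in one non-basic step that spares the aryl carbonate, whose electron demand also lowers the rival aryl shift.

Step 3
Reactants: 3 tert-butyl 3-{4-[(benzyloxycarbonyl)oxy]phenyl}-3-oxopropanoate
Product: 4 tert-butyl (3R)-3-{4-[(benzyloxycarbonyl)oxy]phenyl}-3-hydroxypropanoate
Conditions: RuCl[(R,R)-TsDPEN](p-cymene) (1 mol%), HCO2H/Et3N (5:2), EtOAc, 25 °C
Reagents that add atoms: none
Why: Noyori–Ikariya asymmetric transfer hydrogenation of an aryl ketone, in which the (R,R)-complex passes hydride and proton through a six-membered outer-sphere transition state with the aryl group held under the η6-arene by a CH–π contact, which should set the (R)-carbinol while the benzyl carbonate and the tert-butyl ester are left alone.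

**Ring A'' iodide**

Step 4
Reactants: 5 5-methoxyresorcinol
Product: 6 4-iodo-5-methoxybenzene-1,3-diol
Conditions: NIS (1.0 equiv, portionwise), MeCN, −20 to 0 °C, dark
Reagents that add atoms: N-iodosuccinimide, O=C1CCC(=O)N1I
Why: Electrophilic aromatic iodination under non-basic conditions should follow the resorcinol pattern (attack para to one OH and ortho to the other, two equivalent sites) instead of the carbon between the hydroxyls that I2 in aqueous bicarbonate prefers, and the symmetric 2-iodo isomer, which would lead to the wrong O-methyl series, is removed here by chromatography.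

Step 5
Reactants: 6 4-iodo-5-methoxybenzene-1,3-diol
Product: 7 5-(benzyloxy)-2-iodo-3-methoxyphenol
Conditions: BnBr (1.0 equiv), K2CO3 (1.1 equiv), acetone, rt
Reagents that add atoms: benzyl bromide, BrCc1ccccc1
Why: Williamson monoalkylation with one equivalent of halide should go to the open hydroxyl para to iodine, as with 4-haloresorcinols, because the other hydroxyl is flanked by iodine and gives the less nucleophilic phenoxide, and the site is to be confirmed by NOE from OCH2Ph to both ring protons after removal of regioisomer and dibenzyl ether at this cheap stage.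

**Ring B boronate and biaryl**

Step 6
Reactants: 8 3-bromo-4-hydroxybenzaldehyde
Product: 9 4-(allyloxy)-3-bromobenzaldehyde
Conditions: allyl bromide (1.2 equiv), K2CO3, DMF, rt
Reagents that add atoms: allyl bromide, C=CCBr
Why: Williamson etherification gives a base-stable mask for the acidic O4'–H during the two basic palladium steps, which an aryl carbonate would not survive, and the allyl group can later be taken off under neutral conditions.

Step 7
Reactants: 9 4-(allyloxy)-3-bromobenzaldehyde
Product: 10 4-(allyloxy)-3-(4,4,5,5-tetramethyl-1,3,2-dioxaborolan-2-yl)benzaldehyde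
Conditions: B2pin2 (1.2 equiv), PdCl2(dppf) (3 mol%), KOAc (3 equiv), 1,4-dioxane, 85 °C
Reagents that add atoms: bis(pinacolato)diboron, CC1(C)OB(OC1(C)C)B1OC(C)(C)C(C)(C)O1
Why: Miyaura borylation tolerates the aldehyde and puts boron on the electron-poorer ring B, where protodeboronation is much slower than it would be on the trioxygenated ring A''.

Step 8
Reactants: 7 5-(benzyloxy)-2-iodo-3-methoxyphenol; 10 4-(allyloxy)-3-(4,4,5,5-tetramethyl-1,3,2-dioxaborolan-2-yl)benzaldehyde
Product: 11 4-(allyloxy)-3-[4-(benzyloxy)-2-hydroxy-6-methoxyphenyl]benzaldehyde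
Conditions: Pd(OAc)2 (5 mol%), SPhos (10 mol%), K3PO4 (3 equiv), toluene/H2O (10:1), 80 °C, degassed; mildly acidic work-up
Reagents that add atoms: none
Why: Suzuki–Miyaura coupling forms C3'–C8'', the bulky electron-rich biarylphosphine being the standard answer to a doubly ortho-substituted electron-rich iodide and a tri-ortho-substituted biaryl, and only base-stable groups (ethers, aldehyde, phenoxide) are present at this point.

**Assembly**

Step 9
Reactants: 11 4-(allyloxy)-3-[4-(benzyloxy)-2-hydroxy-6-methoxyphenyl]benzaldehyde; 4 tert-butyl (3R)-3-{4-[(benzyloxycarbonyl)oxy]phenyl}-3-hydroxypropanoate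
Product: 12 tert-butyl (3S)-3-{2-[2-(allyloxy)-5-formylphenyl]-5-(benzyloxy)-3-methoxyphenoxy}-3-{4-[(benzyloxycarbonyl)oxy]phenyl}propanoate
Conditions: PPh3 (1.5 equiv), DIAD (1.5 equiv, added last), toluene (concentrated), 0 °C to rt
Reagents that add atoms: none
Why: Mitsunobu etherification in which the ring-A'' phenol, the only acidic OH, displaces the oxyphosphonium group of 4 by SN2 with inversion, turning the (R)-carbinol into (S)-C2'', while the para carbonate holds back the SN1 path and the apolar solvent and low temperature hold back β-elimination to the cinnamate.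

Step 10
Reactants: 12 allyl ether aldehyde from step 9
Product: 13 tert-butyl (3S)-3-[5-(benzyloxy)-2-(5-formyl-2-hydroxyphenyl)-3-methoxyphenoxy]-3-{4-[(benzyloxycarbonyl)oxy]phenyl}propanoate
Conditions: Pd(PPh3)4 (5 mol%), p-toluenesulfinic acid (1.3 equiv), CH2Cl2, rt
Reagents that add atoms: none
Why: Tsuji–Trost-type deallylation in which zerovalent palladium ionises the allyl aryl ether (para-formyl phenoxide is a good leaving group) and the sulfinic acid traps the π-allyl complex as a sulfone while protonating the phenoxide, so that no amine or base meets the carbonate and no C–H acid able to condense with the aldehyde is used.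

Step 11
Reactants: 13 phenol aldehyde from step 10
Product: 14 tert-butyl (3S)-3-[5-(benzyloxy)-2-{2-[(benzyloxycarbonyl)oxy]-5-formylphenyl}-3-methoxyphenoxy]-3-{4-[(benzyloxycarbonyl)oxy]phenyl}propanoate
Conditions: CbzCl (1.2 equiv), Et3N (1.3 equiv), CH2Cl2, 0 °C
Reagents that add atoms: benzyl chloroformate, O=C(Cl)OCc1ccccc1
Why: Carbonate formation as in step 1 on the only free hydroxyl, under an amine base at 0 °C that is too weak to trigger E1cB loss of the β-aryloxy group, makes O4' a poor donor before the second benzylic centre is built.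

Step 12
Reactants: 14 bis(carbonate) aldehyde from step 11
Product: 15 keto diester, that is 14 with CHO replaced by C(=O)CH2CO2tBu (C2'' S)
Conditions: tert-butyl diazoacetate (1.5 equiv, slow addition), SnCl2 (20 mol%), CH2Cl2, rt
Reagents that add atoms: tert-butyl diazoacetate, CC(C)(C)OC(=O)C=[N+]=[N-]
Why: Roskamp homologation as in step 2, chosen because its mild Lewis acid conditions avoid the enolates or bases that would attack the two aryl carbonates or eliminate the β-aryloxy ester.

Step 13
Reactants: 15 keto diester from step 12
Product: 16 hydroxy diester with an (R)-carbinol at the future C2 and (S)-C2''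
Conditions: RuCl[(R,R)-TsDPEN](p-cymene) (2 mol%), HCO2H/Et3N (5:2), EtOAc, 25 °C
Reagents that add atoms: none
Why: The same asymmetric transfer hydrogenation as in step 3, in which the catalyst alone controls the face because C2'' is remote, so the (R,R)-complex should give the (R)-carbinol, and any material of wrong configuration at either centre is now a diastereomer that chromatography can remove.

Step 14
Reactants: 16 hydroxy diester from step 13; 17 3,5-dibenzyloxyphenol
Product: 18 (S,S)-bis(aryl ether) di-tert-butyl ester
Conditions: PPh3 (1.5 equiv), DIAD (1.5 equiv, added last), toluene, 0 °C to rt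
Reagents that add atoms: none
Why: Mitsunobu etherification with the unhindered phenol 17, in which SN2 displacement of the oxyphosphonium group inverts the (R)-carbinol to (S)-C2, the O4' carbonate suppresses the SN1 path, and no other acidic OH in 16 competes.

Step 15
Reactants: 18 (S,S)-bis(aryl ether) di-tert-butyl ester
Product: 19 (S,S)-bis(3-aryloxy-3-arylpropanoic acid)
Conditions: TFA/CH2Cl2 (1:2), Et3SiH (6 equiv), 0 °C to rt; evaporation with toluene, hexane trituration to remove all silicon residues
Reagents that add atoms: none
Why: Acidolysis of tert-butyl esters by alkyl–oxygen fission is the ester release that fits base-labile carbonates and E1cB-prone β-aryloxy esters, and Et3SiH takes up the tert-butyl cation as isobutane before it can alkylate the two phloroglucinol-type rings, while the carbonates keep the benzylic ethers from ionising.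

Step 16
Reactants: 19 (S,S)-bis(3-aryloxy-3-arylpropanoic acid)
Product: 21 benzyl- and benzyl carbonate-protected (2S,2''S)-biflavanone, via bis(trifluoroacetic) mixed anhydride 20 (not isolated)
Conditions: TFAA (3 equiv), CH2Cl2 (0.01 M), 0 °C to rt; quench into cold pH 7 phosphate buffer
Reagents that add atoms: trifluoroacetic anhydride, O=C(OC(=O)C(F)(F)F)C(F)(F)F (supplies the two CF3CO groups of 20, which leave again on ring closure; nothing of it remains in 21)
Why: TFAA converts each carboxyl group into the mixed anhydride 20, the CF3CO2H set free activates its alkanoyl carbonyl, the ring-A carbon ortho to the ether oxygen attacks it, and deprotonation of the arenium ion gives the aryl ketone, which is the known intramolecular Friedel–Crafts acylation of 3-aryloxypropanoic acids to chroman-4-ones, here run twice in one flask. Ring C of unit 1 closes in a six-membered mode (6-exo-trig at the acyl carbon) onto either of the two symmetry-equivalent carbons ortho to O1 of the 3,5-dibenzyloxyphenyl ether, which becomes C4a. Ring C of unit 2 closes in the same mode onto C4a'', the only free carbon ortho to O1'' because the other one, C8'', holds ring B, while C6'' and the carbon para to O1 are out of reach of a three-atom tether. No stereocentre is formed; C2 and C2'' are bystanders whose S configuration should hold because the para carbonates and the β-acyl groups disfavour heterolysis of C2–O1 and C2''–O1''. The same carbonates keep rings B and B''' too electron-poor for the rival five-membered closure to an indanone, so each acyl group has only its trioxygenated ring A as partner. Transfer of the alkanoyl and not the trifluoroacetyl half of 20, and intra- over intermolecular attack, are secured by the six-membered transition state, high dilution, a small excess of TFAA and 0 °C, and each ring is deactivated once acylated.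

Step 17
Reactants: 21 protected (2S,2''S)-biflavanone
Product: 22 target, (2S,2''S)-5,7,4'-trihydroxyflavanone joined C3'–C8'' to 5'',4'''-dihydroxy-7''-methoxyflavanone
Conditions: H2 (1 atm), 10% Pd/C, EtOAc/THF (1:1), rt, stopped when uptake ends; filtration through Celite
Reagents that add atoms: none
Why: Catalytic hydrogenolysis cleaves all five O–CH2Ph bonds in one operation, the two aryl hydrogen carbonates so formed lose CO2 by themselves, and in a neutral aprotic medium at one atmosphere the chelated C4 and C4'' ketones, the cyclic benzylic C2–O1 bonds and the base-sensitive C2 and C2'' centres should stay intact.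

**Compound list**

1 | 4-hydroxybenzaldehyde | O=Cc1ccc(O)cc1 | starting material
2 | benzyl 4-formylphenyl carbonate | O=Cc1ccc(OC(=O)OCc2ccccc2)cc1 | intermediate
3 | tert-butyl 3-{4-[(benzyloxycarbonyl)oxy]phenyl}-3-oxopropanoate | CC(C)(C)OC(=O)CC(=O)c1ccc(OC(=O)OCc2ccccc2)cc1 | intermediate
4 | tert-butyl (3R)-3-{4-[(benzyloxycarbonyl)oxy]phenyl}-3-hydroxypropanoate | O[C@@H](c1ccc(OC(=O)OCc2ccccc2)cc1)CC(=O)OC(C)(C)C | intermediate
5 | 5-methoxyresorcinol | COc1cc(O)cc(O)c1 | starting material
6 | 4-iodo-5-methoxybenzene-1,3-diol | COc1cc(O)cc(O)c1I | intermediate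
7 | 5-(benzyloxy)-2-iodo-3-methoxyphenol | COc1cc(OCc2ccccc2)cc(O)c1I | intermediate
8 | 3-bromo-4-hydroxybenzaldehyde | O=Cc1ccc(O)c(Br)c1 | starting material
9 | 4-(allyloxy)-3-bromobenzaldehyde | C=CCOc1ccc(C=O)cc1Br | intermediate
10 | 4-(allyloxy)-3-(4,4,5,5-tetramethyl-1,3,2-dioxaborolan-2-yl)benzaldehyde | C=CCOc1ccc(C=O)cc1B1OC(C)(C)C(C)(C)O1 | intermediate
11 | 4-(allyloxy)-3-[4-(benzyloxy)-2-hydroxy-6-methoxyphenyl]benzaldehyde | COc1cc(OCc2ccccc2)cc(O)c1-c1cc(C=O)ccc1OCC=C | intermediate
12 | tert-butyl (3S)-3-{2-[2-(allyloxy)-5-formylphenyl]-5-(benzyloxy)-3-methoxyphenoxy}-3-{4-[(benzyloxycarbonyl)oxy]phenyl}propanoate | COc1cc(OCc2ccccc2)cc(O[C@H](c2ccc(OC(=O)OCc3ccccc3)cc2)CC(=O)OC(C)(C)C)c1-c1cc(C=O)ccc1OCC=C | intermediate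
13 | tert-butyl (3S)-3-[5-(benzyloxy)-2-(5-formyl-2-hydroxyphenyl)-3-methoxyphenoxy]-3-{4-[(benzyloxycarbonyl)oxy]phenyl}propanoate | COc1cc(OCc2ccccc2)cc(O[C@H](c2ccc(OC(=O)OCc3ccccc3)cc2)CC(=O)OC(C)(C)C)c1-c1cc(C=O)ccc1O | intermediate
14 | tert-butyl (3S)-3-[5-(benzyloxy)-2-{2-[(benzyloxycarbonyl)oxy]-5-formylphenyl}-3-methoxyphenoxy]-3-{4-[(benzyloxycarbonyl)oxy]phenyl}propanoate | COc1cc(OCc2ccccc2)cc(O[C@H](c2ccc(OC(=O)OCc3ccccc3)cc2)CC(=O)OC(C)(C)C)c1-c1cc(C=O)ccc1OC(=O)OCc1ccccc1 | intermediate
15 | keto diester (14 with CHO replaced by C(=O)CH2CO2tBu; C2'' S) | COc1cc(OCc2ccccc2)cc(O[C@H](c2ccc(OC(=O)OCc3ccccc3)cc2)CC(=O)OC(C)(C)C)c1-c1cc(C(=O)CC(=O)OC(C)(C)C)ccc1OC(=O)OCc1ccccc1 | intermediate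
16 | hydroxy diester ((R)-carbinol at the future C2; C2'' S) | COc1cc(OCc2ccccc2)cc(O[C@H](c2ccc(OC(=O)OCc3ccccc3)cc2)CC(=O)OC(C)(C)C)c1-c1cc([C@H](O)CC(=O)OC(C)(C)C)ccc1OC(=O)OCc1ccccc1 | intermediate
17 | 3,5-dibenzyloxyphenol | Oc1cc(OCc2ccccc2)cc(OCc2ccccc2)c1 | starting material
18 | (S,S)-bis(aryl ether) di-tert-butyl ester | COc1cc(OCc2ccccc2)cc(O[C@H](c2ccc(OC(=O)OCc3ccccc3)cc2)CC(=O)OC(C)(C)C)c1-c1cc([C@@H](Oc2cc(OCc3ccccc3)cc(OCc3ccccc3)c2)CC(=O)OC(C)(C)C)ccc1OC(=O)OCc1ccccc1 | intermediate
19 | (S,S)-bis(3-aryloxy-3-arylpropanoic acid) | COc1cc(OCc2ccccc2)cc(O[C@H](c2ccc(OC(=O)OCc3ccccc3)cc2)CC(=O)O)c1-c1cc([C@@H](Oc2cc(OCc3ccccc3)cc(OCc3ccccc3)c2)CC(=O)O)ccc1OC(=O)OCc1ccccc1 | intermediate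
20 | bis(trifluoroacetic) mixed anhydride of 19 | COc1cc(OCc2ccccc2)cc(O[C@H](c2ccc(OC(=O)OCc3ccccc3)cc2)CC(=O)OC(=O)C(F)(F)F)c1-c1cc([C@@H](Oc2cc(OCc3ccccc3)cc(OCc3ccccc3)c2)CC(=O)OC(=O)C(F)(F)F)ccc1OC(=O)OCc1ccccc1 | intermediate
21 | benzyl- and benzyl carbonate-protected (2S,2''S)-biflavanone | COc1cc(OCc2ccccc2)c2c(c1-c1cc([C@@H]3CC(=O)c4c(OCc5ccccc5)cc(OCc5ccccc5)cc4O3)ccc1OC(=O)OCc1ccccc1)O[C@H](c1ccc(OC(=O)OCc3ccccc3)cc1)CC2=O | intermediate
22 | CNP0237714.1, (2S,2''S)-3',8''-biflavanone (5,7,4',5'',4'''-pentahydroxy-7''-methoxy) | COc1cc(O)c2c(c1-c1cc([C@@H]3CC(=O)c4c(O)cc(O)cc4O3)ccc1O)O[C@H](c1ccc(O)cc1)CC2=O | target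

**Totals:** 17 steps. The longest linear sequence is 12 steps (8 → 9 → 10 → 11 → 12 → 13 → 14 → 15 → 16 → 18 → 19 → 21 → 22).

**Steps most likely to fail**

1. **Step 16 (key step).** Trifluoroacetyl transfer to a still open, strongly activated ring A may compete with the slower of the two closures. The first-formed chromanone then sits in acid while the more crowded unit 2 closes, which invites acid loss of the peri benzyl ethers and creeping ionisation at C2 and C2''. The fallback leaves the anhydride and Brønsted acid manifold, sets out from 19 and comes back at 21. Treatment of 19 with 1-chloro-N,N,2-trimethylprop-1-en-1-amine (CH2Cl2, 0 °C) should give, under neutral conditions and without any trifluoroacetyl donor, the (S,S)-bis(3-aryloxy-3-arylpropanoyl chloride) F1. SnCl4 (CH2Cl2, −78 °C) then drives both acylations through discrete Lewis acid–acyl chloride complexes, at a temperature at which benzyl ethers and the benzylic C–O bonds are inert.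

2. **Step 9.** Slow SN2 attack by a phenol shielded by the twisted ortho aryl ring may give the oxyphosphonium salt time to eliminate towards the cinnamate or to ionise, with erosion of configuration. The fallback reverses the order of C–O and C–C bond formation, sets out from 7 and 4 and comes back at 12. The smaller and more acidic iodophenol 7 is coupled with 4 under the same Mitsunobu conditions to give tert-butyl (3S)-3-[5-(benzyloxy)-2-iodo-3-methoxyphenoxy]-3-{4-[(benzyloxycarbonyl)oxy]phenyl}propanoate F2. The biaryl bond is then made from F2 and boronate 10 by a water-free, weak-base Suzuki–Miyaura coupling (Pd(OAc)2, SPhos, powdered K3PO4, toluene, 60 °C) chosen to spare the carbonate and the β-aryloxy ester.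

3. **Step 5.** The two hydroxyls may be poorly discriminated and overalkylation may occur, because the hydroxyl next to iodine is the more acidic one even though it is the more hindered. The fallback postpones the benzylation until the steric bias is much larger, sets out from 6 and 10 and comes back at 11. Diol 6 is coupled directly with 10 under the conditions of step 8 (one more equivalent of K3PO4) to give 4-(allyloxy)-3-(2,4-dihydroxy-6-methoxyphenyl)benzaldehyde F3. In F3 the hydroxyl beside the twisted, ortho-substituted ring B is strongly shielded and no longer the more acidic one, so BnBr (1.0 equiv) and K2CO3 in acetone should alkylate the open para hydroxyl.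

**Further compounds**

F1 | step 16 | (S,S)-bis(3-aryloxy-3-arylpropanoyl chloride) | COc1cc(OCc2ccccc2)cc(O[C@H](c2ccc(OC(=O)OCc3ccccc3)cc2)CC(=O)Cl)c1-c1cc([C@@H](Oc2cc(OCc3ccccc3)cc(OCc3ccccc3)c2)CC(=O)Cl)ccc1OC(=O)OCc1ccccc1
F2 | step 9 | tert-butyl (3S)-3-[5-(benzyloxy)-2-iodo-3-methoxyphenoxy]-3-{4-[(benzyloxycarbonyl)oxy]phenyl}propanoate | COc1cc(OCc2ccccc2)cc(O[C@H](c2ccc(OC(=O)OCc3ccccc3)cc2)CC(=O)OC(C)(C)C)c1I
F3 | step 5 | 4-(allyloxy)-3-(2,4-dihydroxy-6-methoxyphenyl)benzaldehyde | COc1cc(O)cc(O)c1-c1cc(C=O)ccc1OCC=C
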